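Watch the age of the target.

all flasks: enzyme 1.5 µM
- north-east: starting material 15 mM; second substrate 15 mM; run made earlier
- south-west: starting material 10 mM; second substrate 15 mM; run made earlier
- east: starting material 22 mM; second substrate 15 mM; run made earlier
- south-east: starting material 15 mM; second substrate 30 mM; run made earlier
- dawn: starting material 15 mM; second substrate 15.0 mM; one stirred flow tank at steady state, fed with the mixture as stated, mean residence time 15 min
- winter: starting material 15 mM; second substrate 15.0 mM (fed, over 7.50 min); all but second substrate at the start; second substrate goes in evenly over 7.50 min, the run ends at 15 min; time 15 min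
- noon: starting material 15 mM; second substrate 15.0 mM; a closed flask charged with all of it at once and left for 15 min; time 15 min
- summer: starting material 15 mM (fed, over 7.50 min); second substrate 15.0 mM; all but starting material at the start; starting material goes in evenly over 7.50 min, the run ends at 15 min; time 15 min

| run | time / min | target / % | isomer of the product / % |
|---|---|---|---|
| north-east | 0.667 | 44.4 | 0 |
| north-east | 1.33 | 71.0 | 3.9 |
| north-east | 2.50 | 87.8 | 10.9 |
| north-east | 5.00 | 77.4 | 20.1 |
| north-east | 10.0 | 62.1 | 38.4 |
| south-west | 1.33 | 79.3 | 4.2 |
| south-west | 2.50 | 87.1 | 10.6 |
| south-west | 4.00 | 81.7 | 19.3 |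
| south-west | 8.00 | 67.1 | 32.0 |
| south-west | 15.0 | 56.4 | 43.9 |
| east | 1.33 | 62.4 | 3.4 |
| east | 2.50 | 83.9 | 8.2 |
| east | 4.00 | 82.2 | 16.8 |
| east | 8.00 | 67.7 | 33.1 |
| east | 15.0 | 54.7 | 44.8 |
| south-east | 3.00 | 86.9 | 12.7 |
| south-east | 6.00 | 74.9 | 26.1 |
| south-east | 10.0 | 61.5 | 38.1 |
| south-east | 12.0 | 58.5 | 41.4 |
| south-east | 15.0 | 53.5 | 45.4 |

(readings scatter by 1 percentage point)

- the stated concentrations are those of everything mixed, before any reaction; amounts are the same in each set-up
- the feed brings no volume worth counting
- the earlier runs were made in a closed, stirred flask

1. the set-up with the highest share of target in all that became target or isomer of the product, at the outlet or at the end ("none" if the first two lie within 2 percentage points) (dawn / winter / noon / summer / none)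
2. share of target in all that became target or isomer of the product, at the outlet or at the end, dawn
3. share of target in all that became target or isomer of the product, at the outlet or at the end, winter
4. share of target in all that became target or isomer of the product, at the outlet or at the end, noon
5. share of target in all that became target or isomer of the product, at the outlet or at the end, summer

- In the south-west and east runs the target falls while the sum of target and isomer of the product stays near the charge, so read the share s, target over target plus isomer.
- Take an even split as the end point, as the forecast does. Then work with the fraction left, G = (s − 0.5)/0.5, which starts at 1 for fresh target.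
- From 4.00 min to 15.0 min, those two runs give the relaxation rate λ, the first-order rate at which G closes, of 0.159 /min, as a reading.
- Here is the apparent contradiction: the noon flask runs for 15 min and the dawn tank has a mean residence time τ of 15 min, yet my reckoning leaves more of G in dawn, 0.296, than in noon, 0.0923.
- It clears up once you average. In noon, counting every molecule at the full time τ, G is e^(−λτ). The dawn outlet mixes ages a, and averaging e^(−λa) over a tank's spread of ages gives 1/(1 + λτ), which stands above e^(−λτ), with product younger than τ in the mix.
- So I reckon s at 64.8% for dawn and 54.6% for noon.
- The forecast, on target that relaxes “first order and independent of both charges”, names dawn best: dawn 64.7%, winter 59%, noon 55%, summer 60%.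

The flask gives dawn as best: dawn 64.4%, winter 54.8%, noon 54.8%, summer 59.9%.

    starting material + enzyme ⇌ complex A (K = 1800 /M, k = 29300 /M/s)
    target ⇌ isomer of the product (K = 1.13, k = 0.00120 /s)
    complex B → enzyme + second product (k = 41.3 /s)
    complex A → enzyme + target (k = 195 /s)
    second substrate + enzyme ⇌ complex B (K = 15.0 /M, k = 1.48 × 10⁵ /M/s)

With the step from second substrate + enzyme to complex B struck out, winter gives 54.7% against 54.8%. Now put λ to work on summer, taking its target as made evenly over 7.50 min, so that ages run from 7.50 min to 15 min. Averaging e^(−λa) over that span gives G = 0.178, hence s = 58.9%, and summer stands at 59.9%.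

All runs were generated by integration with constants of no real substance, and the scatter is random.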